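The route rests on the bond between the vinylic CH (the alkene carbon remote from ring A) and the benzylic CH2 of ring B, the 4-bromo-3,5-dihydroxyphenyl ring. A Zweifel olefination makes it: the benzylic Grignard reagent of ring B adds to boron of an (E)-alkenyl pinacol boronate carrying ring A (the bromo-methoxy-phenol ring); iodine triggers 1,2-migration of the benzyl group from boron to the vinylic carbon, and methoxide-induced anti-elimination turns the E boronate into the Z alkene. The step exploits the skipped ArCH2–CH=CH–CH2Ar unit, a benzylic carbanion meeting a boron-bearing vinylic carbon, and needs no low-valent transition metal, so both aryl C–Br bonds survive.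

Key step: step 9

Remark: intermediates 3 and 16 carry transient stereocentres and are racemic; 16 is drawn as one enantiomer of the single diastereomer that anti-addition should give.

Step 1
Reactants: 1 4-methoxyphenol
Product: 2 1-(allyloxy)-4-methoxybenzene
Conditions: allyl bromide, K2CO3, acetone, reflux
Reagents that add atoms: allyl bromide, C=CCBr
Why: Williamson ether synthesis, in which the potassium phenoxide is O-alkylated by the reactive allylic bromide.

Step 2
Reactants: 2 1-(allyloxy)-4-methoxybenzene
Product: 4 2-allyl-4-methoxyphenol, via ortho-dienone 3 (not isolated)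
Conditions: N,N-diethylaniline, 200 °C, sealed tube
Reagents that add atoms: none
Why: aromatic Claisen rearrangement, a [3,3] shift to one of the two equivalent ortho positions followed by tautomerisation of the dienone, so only one regioisomer can form.

Step 3
Reactants: 4 2-allyl-4-methoxyphenol
Product: 5 2-allyl-4-methoxy-1-(methoxymethoxy)benzene
Conditions: MOMCl, iPr2NEt, CH2Cl2, 0 °C to rt
Reagents that add atoms: chloromethyl methyl ether, COCCl
Why: acetal protection of the phenol by O-alkylation, which masks the phenol against the Grignard reagent and iodine of step 9 and switches ring bromination away from the position ortho to the free hydroxyl.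

Step 4
Reactants: 5 2-allyl-4-methoxy-1-(methoxymethoxy)benzene
Product: 6 1-allyl-4-bromo-5-methoxy-2-(methoxymethoxy)benzene
Conditions: NBS, MeCN, 0 °C, dark
Reagents that add atoms: N-bromosuccinimide, O=C1CCC(=O)N1Br
Why: electrophilic aromatic bromination, expected at the carbon ortho to OMe and para to the allyl-bearing carbon (as 2,5-dimethoxytoluene brominates at C4), while NBS in MeCN without radical initiation should leave the terminal alkene alone.

Step 5
Reactants: 6 1-allyl-4-bromo-5-methoxy-2-(methoxymethoxy)benzene
Product: 7 (E)-2-[3-[4-bromo-5-methoxy-2-(methoxymethoxy)phenyl]prop-1-en-1-yl]-4,4,5,5-tetramethyl-1,3,2-dioxaborolane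
Conditions: vinylboronic acid pinacol ester (3 equiv), second-generation Grubbs catalyst (H2IMes)(PCy3)Cl2Ru=CHPh (5 mol %), CH2Cl2, 40 °C
Reagents that add atoms: vinylboronic acid pinacol ester, C=CB1OC(C)(C)C(C)(C)O1
Why: olefin cross-metathesis of an allylarene with a vinyl boronate, driven by loss of ethylene and expected to favour the E alkenyl boronate because of the bulk of the pinacol boronate group; any Z isomer is removed by chromatography.

Step 6
Reactants: 8 methyl 4-bromo-3,5-dihydroxybenzoate
Product: 9 methyl 4-bromo-3,5-bis(methoxymethoxy)benzoate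
Conditions: MOMCl (2.5 equiv), iPr2NEt, CH2Cl2, 0 °C to rt
Reagents that add atoms: chloromethyl methyl ether, COCCl
Why: twofold acetal protection of the phenols by O-alkylation, giving ethers that are stable to hydride, magnesium and methoxide and are cleavable later without touching the methyl ether of ring A.

Step 7
Reactants: 9 methyl 4-bromo-3,5-bis(methoxymethoxy)benzoate
Product: 11 [4-bromo-3,5-bis(methoxymethoxy)phenyl]methanol, via aldehyde 10 (not isolated)
Conditions: iBu2AlH (2.5 equiv), CH2Cl2, −78 to 0 °C; aqueous potassium sodium tartrate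
Reagents that add atoms: none
Why: hydride reduction of the ester to the benzylic alcohol by an aluminium hydride that does not reduce aryl bromides or acetals.

Step 8
Reactants: 11 [4-bromo-3,5-bis(methoxymethoxy)phenyl]methanol
Product: 13 2-bromo-5-(chloromethyl)-1,3-bis(methoxymethoxy)benzene, via mesylate 12 (not isolated)
Conditions: MsCl, Et3N, CH2Cl2, 0 °C; then LiCl, DMF, rt
Reagents that add atoms: lithium chloride, [Li+].[Cl-]
Why: sulfonylation followed by SN2 displacement with chloride, a base-buffered chlorination that keeps the acid-labile MOM ethers intact.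

Step 9
Reactants: 7 (E)-2-[3-[4-bromo-5-methoxy-2-(methoxymethoxy)phenyl]prop-1-en-1-yl]-4,4,5,5-tetramethyl-1,3,2-dioxaborolane, 13 2-bromo-5-(chloromethyl)-1,3-bis(methoxymethoxy)benzene
Product: 17 (Z)-1-[4-bromo-5-methoxy-2-(methoxymethoxy)phenyl]-4-[4-bromo-3,5-bis(methoxymethoxy)phenyl]but-2-ene, via benzylic Grignard reagent 14 (not isolated), via boronate ate complex 15 (not isolated), via beta-iodo boronic ester 16 (not isolated)
Conditions: 13 (1.5 equiv), Mg turnings, 2-MeTHF, 0 °C; then 7, THF, −78 to 0 °C; I2, THF, −78 °C; NaOMe, MeOH, −78 °C to rt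
Reagents that add atoms: none
Why: Magnesium inserts into the benzylic C–Cl bond of 13, the Grignard reagent 14 adds to the empty orbital on boron of 7 to give ate complex 15, iodine forms an iodonium ion on the alkenyl group, and the benzyl group migrates from boron to the boron-bearing vinylic carbon anti to the new C–I bond, which makes the new C–C bond and gives 16. The closest known reaction type is the Zweifel olefination in its Evans–Matteson form, where an alkenylboronic ester is combined with an organolithium or Grignard reagent before I2 and NaOMe. No ring is closed and the product has no stereocentre; the alkene geometry is the stereochemical element, fixed by anti-addition of benzyl and iodine across the E double bond followed by methoxide-triggered anti-elimination of boron and iodide, which inverts E to Z. The step needs magnesium insertion at the benzylic chloride and not at the aryl bromide, which the higher reactivity of a benzylic C–Cl bond at 0 °C and the electron-rich, doubly ortho-substituted aryl C–Br bond should secure, and it needs benzyl to migrate in preference to pinacol oxygen, which the higher migratory aptitude of carbon on a boronate secures. Because no low-valent transition metal is present, neither aryl bromide can undergo oxidative addition, and the MOM ethers are inert to the Grignard reagent, iodine and methoxide.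

Step 10
Reactants: 17 (Z)-1-[4-bromo-5-methoxy-2-(methoxymethoxy)phenyl]-4-[4-bromo-3,5-bis(methoxymethoxy)phenyl]but-2-ene
Product: 18 colpol
Conditions: HCl (1.25 M in MeOH), MeOH/THF, 40 °C
Reagents that add atoms: none
Why: acid-catalysed acetal exchange should remove the three MOM groups as dimethoxymethane while the aryl methyl ether, the aryl bromides and the unconjugated Z alkene are stable to dilute methanolic acid.

Compound list
1 | 4-methoxyphenol | COc1ccc(O)cc1 | starting material
2 | 1-(allyloxy)-4-methoxybenzene | C=CCOc1ccc(OC)cc1 | intermediate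
3 | 6-allyl-4-methoxycyclohexa-2,4-dien-1-one (racemic, formed in situ) | C=CCC1C=C(OC)C=CC1=O | intermediate
4 | 2-allyl-4-methoxyphenol | C=CCc1cc(OC)ccc1O | intermediate
5 | 2-allyl-4-methoxy-1-(methoxymethoxy)benzene | C=CCc1cc(OC)ccc1OCOC | intermediate
6 | 1-allyl-4-bromo-5-methoxy-2-(methoxymethoxy)benzene | C=CCc1cc(OC)c(Br)cc1OCOC | intermediate
7 | (E)-2-[3-[4-bromo-5-methoxy-2-(methoxymethoxy)phenyl]prop-1-en-1-yl]-4,4,5,5-tetramethyl-1,3,2-dioxaborolane | COCOc1cc(Br)c(OC)cc1C/C=C/B1OC(C)(C)C(C)(C)O1 | intermediate
8 | methyl 4-bromo-3,5-dihydroxybenzoate | COC(=O)c1cc(O)c(Br)c(O)c1 | starting material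
9 | methyl 4-bromo-3,5-bis(methoxymethoxy)benzoate | COCOc1cc(C(=O)OC)cc(OCOC)c1Br | intermediate
10 | 4-bromo-3,5-bis(methoxymethoxy)benzaldehyde (formed in situ) | COCOc1cc(C=O)cc(OCOC)c1Br | intermediate
11 | [4-bromo-3,5-bis(methoxymethoxy)phenyl]methanol | COCOc1cc(CO)cc(OCOC)c1Br | intermediate
12 | 4-bromo-3,5-bis(methoxymethoxy)benzyl methanesulfonate (formed in situ) | COCOc1cc(COS(C)(=O)=O)cc(OCOC)c1Br | intermediate
13 | 2-bromo-5-(chloromethyl)-1,3-bis(methoxymethoxy)benzene | COCOc1cc(CCl)cc(OCOC)c1Br | intermediate
14 | [4-bromo-3,5-bis(methoxymethoxy)benzyl]magnesium chloride (formed in situ) | COCOc1cc(C[Mg]Cl)cc(OCOC)c1Br | intermediate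
15 | chloromagnesium (E)-alkenyl(benzyl)pinacolatoborate, the ate complex of 7 and 14 (formed in situ) | COCOc1cc(Br)c(OC)cc1C/C=C/[B-]1(Cc2cc(OCOC)c(Br)c(OCOC)c2)OC(C)(C)C(C)(C)O1.[Mg+]Cl | intermediate
16 | rac-2-[(2S,3S)-1-[4-bromo-3,5-bis(methoxymethoxy)phenyl]-4-[4-bromo-5-methoxy-2-(methoxymethoxy)phenyl]-3-iodobutan-2-yl]-4,4,5,5-tetramethyl-1,3,2-dioxaborolane (formed in situ) | COCOc1cc(Br)c(OC)cc1C[C@H](I)[C@H](Cc1cc(OCOC)c(Br)c(OCOC)c1)B1OC(C)(C)C(C)(C)O1 | intermediate
17 | (Z)-1-[4-bromo-5-methoxy-2-(methoxymethoxy)phenyl]-4-[4-bromo-3,5-bis(methoxymethoxy)phenyl]but-2-ene | COCOc1cc(Br)c(OC)cc1C/C=C\Cc1cc(OCOC)c(Br)c(OCOC)c1 | intermediate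
18 | colpol, 2-bromo-5-[(Z)-4-(4-bromo-2-hydroxy-5-methoxyphenyl)but-2-en-1-yl]benzene-1,3-diol | COc1cc(C/C=C\Cc2cc(O)c(Br)c(O)c2)c(O)cc1Br | target

Total step count: 10. Longest linear sequence: 7 steps (steps 1, 2, 3, 4, 5, 9, 10); the ring B branch (steps 6, 7, 8) joins at step 9.

Steps most likely to fail

Step 9. Three processes threaten it: Wurtz homocoupling or magnesium insertion at the aryl C–Br bond while the Grignard reagent forms; incomplete or reversible ate-complex formation between an organomagnesium and a pinacol ester; and direct iodinolysis of the benzyl–boron bond in place of migration. The fallback sets out from 7 and 13 and comes back at 17. Compound 7 would be treated with Br2 (CH2Cl2, −78 °C) to give the anti-dibromide 2-[rac-(1R,2S)-1,2-dibromo-3-[4-bromo-5-methoxy-2-(methoxymethoxy)phenyl]propyl]-4,4,5,5-tetramethyl-1,3,2-dioxaborolane F1, which is not isolated. NaOMe in MeOH would then cause anti-elimination of boron and bromide to (Z)-1-bromo-3-[4-bromo-5-methoxy-2-(methoxymethoxy)phenyl]prop-1-ene F2. Chloride 13 would be converted with Zn dust and LiCl (THF, rt) into [4-bromo-3,5-bis(methoxymethoxy)benzyl]zinc chloride F3. Negishi coupling of F2 with F3 (Pd(PPh3)4, THF, rt) should give 17 with retention of the Z geometry, since the alkenyl C–Br bond should add to zerovalent palladium faster than the two electron-rich, ortho-substituted aryl C–Br bonds.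

Step 5. Incomplete E selectivity, migration of the allyl double bond into conjugation with ring A by ruthenium hydride species, and homodimerisation of the allylarene may erode the yield and the geometric purity on which step 9 depends. The fallback sets out from 6 and comes back at 7. Oxidative cleavage of the alkene (OsO4 catalytic, NaIO4, 2,6-lutidine, dioxane/H2O) would give 2-[4-bromo-5-methoxy-2-(methoxymethoxy)phenyl]acetaldehyde F4. A boron-Wittig olefination of F4 with lithiated bis(pinacolboryl)methane (CH2(Bpin)2, lithium 2,2,6,6-tetramethylpiperidide, THF, −78 °C to rt) should then give the E alkenyl boronate 7 stereoselectively.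

Step 4. Addition of electrophilic bromine to the allyl double bond and partial bromination ortho to the MOM ether may compete with the wanted ring bromination. The fallback sets out from 5 and comes back at 6. Bromine (2.1 equiv, NaHCO3, CH2Cl2, 0 °C) would deliberately saturate the alkene and brominate the ring, giving racemic 1-bromo-4-(2,3-dibromopropyl)-2-methoxy-5-(methoxymethoxy)benzene F5. Reductive debromination of the vicinal dibromide (Zn dust, AcOH, EtOH, 0 °C to rt) should then regenerate the allyl group and give 6, the aryl bromide being inert to zinc under these conditions.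

Further compounds
F1 | step 9 | 2-[rac-(1R,2S)-1,2-dibromo-3-[4-bromo-5-methoxy-2-(methoxymethoxy)phenyl]propyl]-4,4,5,5-tetramethyl-1,3,2-dioxaborolane | COCOc1cc(Br)c(OC)cc1C[C@H](Br)[C@H](Br)B1OC(C)(C)C(C)(C)O1
F2 | step 9 | (Z)-1-bromo-3-[4-bromo-5-methoxy-2-(methoxymethoxy)phenyl]prop-1-ene | COCOc1cc(Br)c(OC)cc1C/C=C\Br
F3 | step 9 | [4-bromo-3,5-bis(methoxymethoxy)benzyl]zinc chloride | COCOc1cc(C[Zn]Cl)cc(OCOC)c1Br
F4 | step 5 | 2-[4-bromo-5-methoxy-2-(methoxymethoxy)phenyl]acetaldehyde | COCOc1cc(Br)c(OC)cc1CC=O
F5 | step 4 | 1-bromo-4-(2,3-dibromopropyl)-2-methoxy-5-(methoxymethoxy)benzene (racemic) | COCOc1cc(Br)c(OC)cc1CC(Br)CBr
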